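| flask | starting material | protic impurity | free catalyst | added ligand | remark | time |
|---|---|---|---|---|---|---|
| delta | 1 M (fed, over 8.0 h) | 0.50 M | 0.46 mM | 1.5 mM | run made earlier; the fed solution adds 0.10 times the starting volume |  |
| theta | 1 M (fed, over 8.0 h) | 0.50 M | 0.94 mM | 1.5 mM | run made earlier; the fed solution adds 0.10 times the starting volume |  |
| eta | 1 M (fed, over 8.0 h) | 0.50 M | 1.5 mM | 1.5 mM | run made earlier; the fed solution adds 0.10 times the starting volume |  |
| grey | 1.0 M (fed, over 8.0 h) | 0.500 M | 0.50 mM | 1.5 mM | the fed solution adds 0.10 times the starting volume | 4.0 d |
| red | 1.0 M (fed, over 8.0 h) | 0.500 M | 1.0 mM | 1.5 mM | the fed solution adds 0.10 times the starting volume | 4.0 d |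
| ochre | 1.0 M (fed, over 8.0 h) | 0.500 M | 2.0 mM | 1.5 mM | the fed solution adds 0.10 times the starting volume | 4.0 d |

| run | time / d | target / % | starting material / % |
|---|---|---|---|
| delta | 0.333 | 5.0 | 63.0 |
| delta | 1.04 | 17.8 | 36.1 |
| delta | 1.67 | 23.3 | 25.3 |
| delta | 3.00 | 35.5 | 15.1 |
| delta | 4.00 | 39.8 | 10.2 |
| theta | 0.333 | 8.9 | 59.9 |
| theta | 0.625 | 21.2 | 34.8 |
| theta | 1.04 | 31.3 | 20.6 |
| theta | 2.00 | 42.1 | 6.9 |
| theta | 4.00 | 50.1 | 1.1 |
| eta | 0.333 | 14.0 | 52.2 |
| eta | 0.625 | 32.2 | 27.1 |
| eta | 1.04 | 40.9 | 10.6 |
| eta | 2.00 | 51.4 | 1.0 |
| eta | 4.00 | 52.2 | 0.7 |

(readings scatter by 1 percentage point)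

* amount of target at the end, in percent of the starting material charged for grey, red, ochre, in this order
* the shape of the row from first to last (falls all the way / falls, then rises / hardly changes / rises, then falls / rises all the way)

- amounts are per litre of the starting volume; all of the dose is in the solution fed
- the numbers in the tables scatter with a standard deviation of 1 percentage point
- "hardly changes" means that all values lie within two and a half points (for a concentration: within two and a half percent of the largest)

- A small charge of free catalyst has to work through a large charge of starting material, so I follow the rate at which the starting material disappears, and I take delta, the run with the lowest charged c(free catalyst), as my measure.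
- In delta, the rate over the first stretch after the feed is 7.76 times the rate over the last stretch. Two slowings multiply to give this factor.
- The first slowing is that a second path, which takes starting material without giving target, stops. Target plus starting material in delta stands at 48.6 % at 1.67 d and 50.0 % at 4.00 d, level within the scatter, so I read the loss as over by then.
- The time in which the starting material falls by the factor e after that loss, the tail time constant of a pseudo-first-order decay, reads 2.56 d in delta. It is longer than the 1.27 d of the early stretch, which gives a factor of 2.02.
- The second slowing is the shrinking starting material itself, which supplies the remaining factor of 3.84.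
- I assume the tail time constant goes inversely with the charged c(free catalyst). That gives 2.36 d for grey, 1.18 d for red and 0.590 d for ochre.
- My grey residue is delta's final reading shrunk by the extra time constants, 8.91 %, so I put target at 41.1 %.
- The same step from theta gives red 50.3 %.
- Ochre has 6.78 time constants in 4.0 d, so I take its residue as negligible. I extend the final sum of target and starting material from delta through eta and reach 54.3 %, above the forecast for ochre.
- The forecast gives 41.5 %, 50.5 % and 53 %, a row that rises all the way, on the ground that the loss “stops once the impurity is used up”.

The simulation gives 42.1 %, 49.9 % and 55.5 %, a row that rises all the way.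

    free catalyst + added ligand ⇌ idle complex (K = 900 M⁻¹, k = 0.0470 M⁻¹ s⁻¹)
    starting material + free catalyst ⇌ catalyst intermediate A (K = 1.80 M⁻¹, k = 0.0410 M⁻¹ s⁻¹)
    catalyst intermediate A ⇌ catalyst intermediate B (K = 1.30, k = 0.130 s⁻¹)
    starting material + protic impurity → quenched substrate (k = 1.10 × 10⁻⁴ M⁻¹ s⁻¹)
    catalyst intermediate B → free catalyst + target (k = 0.0470 s⁻¹)

In grey, the turning of starting material and protic impurity into quenched substrate had 99.7 % of its turnover up to 4.00 d behind it at 2.00 d, with 0.285 % of the impurity left. After that, grey's starting material fell from 20.8 % to 7.92 % by 4.00 d, a tail time constant of 2.07 d against my 2.36 d, and in red the same stretch, from 6.53 % to 0.636 %, gives 0.859 d against my 1.18 d.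

Readings and results were generated by integration on assumed constants; scatter was added.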